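**Assumption:** the SMILES is taken as the absolute configuration, (1R,4aS,8aS) on the decalin. This is the enantiomeric (ent-) drimane series with a trans ring fusion and the CH2OAr cis to the angular methyl, so sclareolide-type starting materials do not fit. Atom labels below use drimane numbering (C3, C6 ketones; C7=C8; C11 = CH2O).

## Retrosynthetic overview

1. Target ⇒ C3 ketone unmasked last from an isopropenyl group (the original carvone stereocenter); aryl ether from Mitsunobu coupling of umbelliferone with the C11 alcohol.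
2. 6-Oxo-7-ene with C5-H and C9-H ⇒ hydrolysis and conjugation of a 6-ethoxy-5,8-diene (C5 and C9 set thermodynamically under control of C10).
3. Ring B ⇒ Diels–Alder reaction of a ring-A 2-ethoxy diene with methyl but-2-ynoate (forms C7–C8 and C9–C10, sets quaternary C10).
4. Diene ⇒ Stille coupling of the enol triflate of 6,6-dimethyl-dihydrocarvone.
5. Ring A is bought as (R)-(−)-carvone; ring B is formed second, by the cycloaddition.

## Route

**Step 1**
Reactants: 1, (R)-(−)-carvone
Product: 2, (5R)-2,6-dimethyl-5-(prop-1-en-2-yl)cyclohex-2-en-1-one (C6 epimers, trans major)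
Conditions: LDA, THF, −78 °C; MeI, −78 → 0 °C
Reagents that add atoms: iodomethane, CI
Why: Kinetic α′-deprotonation gives the cross-conjugated enolate, which is C-methylated (enolate alkylation); the new C6 center is removed in step 2.

**Step 2**
Reactants: 2
Product: 3, (5S)-2,6,6-trimethyl-5-(prop-1-en-2-yl)cyclohex-2-en-1-one (6,6-dimethylcarvone)
Conditions: LDA, THF–DMPU, −78 °C; MeI, → rt
Reagents that add atoms: iodomethane, CI
Why: A second kinetic α′-alkylation installs the gem-dimethyl group (future C4) next to the untouched carvone stereocenter (future C3).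

**Step 3**
Reactants: 3
Product: 4, (5S)-2,6,6-trimethyl-5-(prop-1-en-2-yl)cyclohex-1-en-1-yl trifluoromethanesulfonate
Conditions: L-Selectride, THF, −78 °C; then PhNTf2, −78 → 0 °C
Reagents that add atoms: N-phenylbis(trifluoromethanesulfonimide), O=S(=O)(N(c1ccccc1)S(=O)(=O)C(F)(F)F)C(F)(F)F
Why: Conjugate hydride reduction of the enone gives a single regiodefined enolate (the other α-carbon is quaternary), trapped as the tetrasubstituted enol triflate.

**Step 4**
Reactants: 4; 5, tributyl(1-ethoxyvinyl)stannane
Product: 6, (4S)-2-(1-ethoxyethenyl)-1,3,3-trimethyl-4-(prop-1-en-2-yl)cyclohex-1-ene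
Conditions: Pd(PPh3)4, LiCl, CuI, THF, 65 °C
Reagents that add atoms: 5, CCCC[Sn](CCCC)(CCCC)C(=C)OCC
Why: Stille coupling of the hindered vinyl triflate (as used for 2,6,6-trimethylcyclohexenyl triflates) gives the 2-ethoxy diene that carries the future C6 oxygen.

**Step 5 (key step)**
Reactants: 6; 7, methyl but-2-ynoate
Product: 8, methyl (6S,8aR)-4-ethoxy-2,5,5,8a-tetramethyl-6-(prop-1-en-2-yl)-3,5,6,7,8,8a-hexahydronaphthalene-1-carboxylate
Conditions: 7 (5 equiv), BHT, PhMe, 140 °C, sealed tube; chromatography to remove the minor C10 epimer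
Reagents that add atoms: 7, CC#CC(=O)OC
Why: Thermal Diels–Alder reaction forms ring B with the nucleophilic CH2 terminus bonding to the ynoate β-carbon and C10 to the α-carbon ("para" to OEt). The alkyne should add to the face away from the axial C4 methyl in the product-like half-chair that keeps the isopropenyl equatorial, so the new C10 methyl is cis to the isopropenyl. This is remote 1,4-induction, so expect only about 4:1; the minor epimer must be removed here because it would become the enantiomer after step 9.

**Step 6**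
Reactants: 8
Product: 9, [(6S,8aS)-4-ethoxy-2,5,5,8a-tetramethyl-6-(prop-1-en-2-yl)-3,5,6,7,8,8a-hexahydronaphthalen-1-yl]methanol
Conditions: DIBAL-H, CH2Cl2, −78 °C; Rochelle salt workup
Reagents that add atoms: none
Why: 1,2-Reduction of the enoate to the allylic alcohol; no ketone is present yet (C6 is an enol ether, C3 an isopropenyl), so no chemoselectivity problem arises.

**Step 7**
Reactants: 9
Product: 10, (4R,4aS,7S,8aR)-4-(hydroxymethyl)-3,4a,8,8-tetramethyl-7-(prop-1-en-2-yl)-4a,5,6,7,8,8a-hexahydronaphthalen-1(4H)-one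
Conditions: 0.5 M HCl, THF, 0 °C; then DBU, CH2Cl2, rt
Reagents that add atoms: water, O
Why: Enol ether hydrolysis gives the 6-ketone, and DBU moves the 8(9)-alkene into conjugation through the dienolate. This sets C5 (trans fusion) and C9 (equatorial CH2OH, cis to the C10 methyl) as the expected thermodynamic epimers under control of C10.

**Step 8**
Reactants: 10; 11, umbelliferone (7-hydroxycoumarin)
Product: 12, 7-{[(1R,4aR,6S,8aS)-2,5,5,8a-tetramethyl-4-oxo-6-(prop-1-en-2-yl)-1,4,4a,5,6,7,8,8a-octahydronaphthalen-1-yl]methoxy}-2H-chromen-2-one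
Conditions: PPh3, DIAD, THF, 0 °C → rt
Reagents that add atoms: 11, Oc1ccc2ccc(=O)oc2c1
Why: Mitsunobu etherification; the acidic phenol (pKa about 7.8) displaces the primary alkoxyphosphonium at C11 by SN2, and no stereocenter is touched.

**Step 9**
Reactants: 12
Product: 13, epi-conferdione (target)
Conditions: O3, CH2Cl2–MeOH, −78 °C (Sudan III endpoint); FeSO4·7H2O, TEMPO, 0 °C → rt; then MMPP
Reagents that add atoms: TEMPO (supplies the ketone oxygen), CC1(C)CCCC(C)(C)N1[O]
Why: Oxodealkenylation: ozone takes the isopropenyl (the enone and coumarin alkenes are deactivated), Fe(II) fragments the α-methoxy hydroperoxide to the C3 radical, and TEMPO trapping then peracid oxidation gives the C3 ketone. The carvone stereocenter is erased only after it has set C10.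

## Compound list

1 | (R)-(−)-carvone | CC1=CC[C@H](CC1=O)C(C)=C | starting material
2 | (5R)-2,6-dimethyl-5-(prop-1-en-2-yl)cyclohex-2-en-1-one (C6 epimers) | CC1=CC[C@@H](C(C)=C)C(C)C1=O | intermediate
3 | (5S)-2,6,6-trimethyl-5-(prop-1-en-2-yl)cyclohex-2-en-1-one | CC1=CC[C@@H](C(C)=C)C(C)(C)C1=O | intermediate
4 | (5S)-2,6,6-trimethyl-5-(prop-1-en-2-yl)cyclohex-1-en-1-yl triflate | CC1=C(OS(=O)(=O)C(F)(F)F)C(C)(C)[C@H](C(C)=C)CC1 | intermediate
5 | tributyl(1-ethoxyvinyl)stannane | CCCC[Sn](CCCC)(CCCC)C(=C)OCC | starting material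
6 | (4S)-2-(1-ethoxyethenyl)-1,3,3-trimethyl-4-(prop-1-en-2-yl)cyclohex-1-ene | CCOC(=C)C1=C(C)CC[C@@H](C(C)=C)C1(C)C | intermediate
7 | methyl but-2-ynoate | CC#CC(=O)OC | starting material
8 | methyl (6S,8aR)-4-ethoxy-2,5,5,8a-tetramethyl-6-(prop-1-en-2-yl)-3,5,6,7,8,8a-hexahydronaphthalene-1-carboxylate | CC1=C(C(=O)OC)[C@]2(C)CC[C@@H](C(C)=C)C(C)(C)C2=C(OCC)C1 | intermediate
9 | [(6S,8aS)-4-ethoxy-2,5,5,8a-tetramethyl-6-(prop-1-en-2-yl)-3,5,6,7,8,8a-hexahydronaphthalen-1-yl]methanol | CC1=C(CO)[C@]2(C)CC[C@@H](C(C)=C)C(C)(C)C2=C(OCC)C1 | intermediate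
10 | (4R,4aS,7S,8aR)-4-(hydroxymethyl)-3,4a,8,8-tetramethyl-7-(prop-1-en-2-yl)-4a,5,6,7,8,8a-hexahydronaphthalen-1(4H)-one | CC1=CC(=O)[C@@H]2C(C)(C)[C@H](C(C)=C)CC[C@@]2(C)[C@@H]1CO | intermediate
11 | umbelliferone (7-hydroxy-2H-chromen-2-one) | Oc1ccc2ccc(=O)oc2c1 | starting material
12 | 7-{[(1R,4aR,6S,8aS)-2,5,5,8a-tetramethyl-4-oxo-6-(prop-1-en-2-yl)-1,4,4a,5,6,7,8,8a-octahydronaphthalen-1-yl]methoxy}-2H-chromen-2-one | CC1=CC(=O)[C@@H]2C(C)(C)[C@H](C(C)=C)CC[C@@]2(C)[C@@H]1COc1ccc2ccc(=O)oc2c1 | intermediate
13 | epi-conferdione, 7-{[(1R,4aS,8aS)-2,5,5,8a-tetramethyl-4,6-dioxo-1,4,4a,5,6,7,8,8a-octahydronaphthalen-1-yl]methoxy}-2H-chromen-2-one | CC1=CC(=O)[C@@H]2C(C)(C)C(=O)CC[C@@]2(C)[C@@H]1COc1ccc2ccc(=O)oc2c1 | target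

## Totals and main risks

Total steps: 9. Longest linear sequence: 9 (from (R)-carvone).

Steps most likely to fail:

1. **Step 5 (Diels–Alder).** The diene terminus is tetrasubstituted and the controlling stereocenter is 1,4-remote, so both rate and facial selectivity are uncertain. Fallback: move the isopropenyl next to the reacting terminus. Start from (S)-carvone: C6 methylation, ethynyl Grignard addition, PCC oxidative transposition, then KOtBu/MeI deconjugative methylation give a ring-A enyne with the isopropenyl on C1 and the C3 ketone in place. Convert the alkyne to a 2-acyloxy diene, run the cycloaddition (dienophile forced anti to the adjacent group), and delete the isopropenyl by hydrodealkenylation (O3; FeSO4/PhSH) instead of oxidizing it.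

2. **Step 9 (oxodealkenylation on the full molecule).** Risks are ozone selectivity against the enone and coumarin, and trapping of a hindered radical next to a quaternary carbon. Fallback: classical stepwise degradation before the coumarin is attached. On 10 with C11-OH silylated: OsO4/NaIO4 to the C3 methyl ketone, Baeyer–Villiger to the acetate, methanolysis, and oxidation of the C3 alcohol; then desilylate and do the Mitsunobu last.

3. **Step 8 (Mitsunobu at the β-branched C11 beside the quaternary C10, with an acidic vinylogous C9-H).** Risks are slow SN2 or elimination to the exocyclic diene. Fallback: form the C–O bond earlier on the unhindered allylic alcohol 9 (Mitsunobu with 11 before step 7), then unveil and conjugate the enone under buffered acid instead of DBU, to avoid 1,6-elimination of the phenoxide.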